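**Retrosynthetic overview**
1. The last event is a Schenck ene reaction of singlet oxygen with the tetrasubstituted C4=C5 olefin of methyl 3β-angeloyloxyeudesma-4,11(13)-dien-12-oate; it installs the 5α-hydroperoxide and the C4=C15 methylene together.
2. That diene ester comes from a 3-oxo-4-ene bicycle (Luche reduction, angeloylation) whose ketal-protected C7 acetyl group is turned into the acrylate by enol triflate methoxycarbonylation.
3. Ring A is closed at C1–C10 by an MHAT-initiated 6-endo radical conjugate addition: the tertiary C10 radical made from the C9=C10 olefin adds to C1 of a C1=C2–C3=O vinyl ketone, and dehydration of the resulting C5 ketol gives the enone.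
4. The cyclisation substrate is made by 1,2-addition of a propionamide enolate (C15/C4/C3) to the C5 carbonyl of an (R)-carvone-derived ring B enone, then vinyl Grignard addition (C2/C1); ring B and C7 are from the chiral pool, so the ring order is B, then A.
5. Enabling feature: C3 carries oxygen and C4=C5/C5–O is aldol-related to it, so C1 is the β-carbon of a C3 enone, while C10 is the methyl-bearing carbon of the trisubstituted C9=C10 olefin of ring B, exactly where hydrogen-atom transfer places a tertiary radical; C7 relays its configuration to C5 and then to C10.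

Key step: step 5

Remark: eudesmane numbering (C1–C15) is used for atoms in all compounds and β is the face of the C10 methyl group; C4 in compounds 7 to 11 is an uncontrolled centre, left undefined in the SMILES, and is removed in step 6.

**Route**

Step 1
Reactants: 1 (R)-(−)-carvone
Product: 3 (5R)-5-acetyl-2-methylcyclohex-2-en-1-one, via ozonide 2 (not isolated)
Conditions: O3, CH2Cl2, −78 °C; then Me2S, −78 °C to rt
Reagents that add atoms: ozone, [O-][O+]=O
Why: Chemoselective ozonolysis, because the electron-rich 1,1-disubstituted isopropenyl olefin reacts far faster than the electron-poor enone olefin; the neutral reductive work-up should not enolise the now α-acidic C7–H, so the single stereocentre is kept.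

Step 2
Reactants: 3 (5R)-5-acetyl-2-methylcyclohex-2-en-1-one
Product: 4 (5R)-2-methyl-5-(2-methyl-1,3-dioxolan-2-yl)cyclohex-2-en-1-one
Conditions: TMSOCH2CH2OTMS, TMSOTf (cat.), CH2Cl2, −78 °C
Reagents that add atoms: 1,2-bis(trimethylsilyloxy)ethane, C[Si](C)(C)OCCO[Si](C)(C)C
Why: TMSOTf-catalysed silyl-transfer ketalisation converts the saturated methyl ketone selectively over the deactivated conjugated carbonyl and, being aprotic and cold, should not epimerise C7.

Step 3
Reactants: 4 (5R)-2-methyl-5-(2-methyl-1,3-dioxolan-2-yl)cyclohex-2-en-1-one; 5 N-methoxy-N-methylpropanamide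
Product: 7 2-[(1S,5R)-1-hydroxy-2-methyl-5-(2-methyl-1,3-dioxolan-2-yl)cyclohex-2-en-1-yl]-N-methoxy-N-methylpropanamide, via lithium enolate 6 (not isolated)
Conditions: 5, LiN(i-Pr)2 (LDA), THF, −78 °C; then 4, −78 °C; AcOH quench at −78 °C
Reagents that add atoms: none
Why: Aldol-type kinetic 1,2-addition of an amide enolate to the enone carbonyl, in which the nucleophile enters axially and anti to the equatorial C7 dioxolanyl group, so that C5 should carry OH cis and the side chain trans to the C7 substituent (the minor C5 epimer is removed by chromatography; C4 forms as a mixture).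

Step 4
Reactants: 7 2-[(1S,5R)-1-hydroxy-2-methyl-5-(2-methyl-1,3-dioxolan-2-yl)cyclohex-2-en-1-yl]-N-methoxy-N-methylpropanamide
Product: 8 4-[(1S,5R)-1-hydroxy-2-methyl-5-(2-methyl-1,3-dioxolan-2-yl)cyclohex-2-en-1-yl]pent-1-en-3-one
Conditions: CH2=CHMgBr (3 equiv), THF, −78 to 0 °C; inverse quench into cold 0.5 M HCl
Reagents that add atoms: vinylmagnesium bromide, C=C[Mg]Br
Why: Weinreb ketone synthesis, in which the first equivalent of Grignard reagent deprotonates the tertiary hydroxyl, the amide takes up one vinyl group without over-addition, and the acidic inverse quench keeps the liberated N,O-dimethylhydroxylamine from adding to the vinyl ketone.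

Step 5
Reactants: 8 4-[(1S,5R)-1-hydroxy-2-methyl-5-(2-methyl-1,3-dioxolan-2-yl)cyclohex-2-en-1-yl]pent-1-en-3-one
Product: 11 (4aS,7R,8aS)-8a-hydroxy-1,4a-dimethyl-7-(2-methyl-1,3-dioxolan-2-yl)octahydronaphthalen-2(1H)-one, via tertiary C10 radical 9 (not isolated), via ring-closed keto radical 10 (not isolated)
Conditions: Fe(acac)3, PhSiH3, EtOH/ethylene glycol (5:1), 60 °C, degassed, high dilution
Reagents that add atoms: none
Why: An iron hydride formed from Fe(acac)3 and PhSiH3 transfers a hydrogen atom to C9 of the electron-rich trisubstituted C9=C10 olefin, the tertiary C10 radical 9 adds to C1, the β-carbon of the C1=C2–C3=O vinyl ketone, and the α-keto radical 10 is reduced and protonated by ethanol to the ketone. The closest known reaction type is the Fe(acac)3/PhSiH3 reductive olefin–enone coupling (MHAT-initiated Giese addition) in its intramolecular form, which is established for building quaternary carbons next to fully substituted centres. Ring A closes in the 6-endo-trig mode, because the in-chain carbonyl directs the nucleophilic radical to the terminal enone carbon and the 5-exo alternative would leave a primary radical. C10, the only new stereocentre that is kept, is set by substrate control: with the C7 dioxolanyl group equatorial on ring B the C5 side chain (trans to it) is axial, so C1 can reach the planar C10 radical only on the α face and the cis-fused ketol with the C10 methyl β (cis to the C7 substituent, 10S) should result, while C4 stays an epimeric mixture that step 6 erases. The step needs hydrogen-atom transfer to the donor olefin and not to the vinyl ketone, and ring closure faster than reduction of radical 9; the polarity match of nucleophilic tertiary radical and electrophilic enone, the six-membered tether and the absence of any other donor olefin (the side-chain olefin of the target is stored as a ketal-protected acetyl group) secure this.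

Step 6
Reactants: 11 (4aS,7R,8aS)-8a-hydroxy-1,4a-dimethyl-7-(2-methyl-1,3-dioxolan-2-yl)octahydronaphthalen-2(1H)-one
Product: 12 (4aS,7R)-1,4a-dimethyl-7-(2-methyl-1,3-dioxolan-2-yl)-4,4a,5,6,7,8-hexahydronaphthalen-2(3H)-one
Conditions: NaOMe (cat.), MeOH, 50 °C
Reagents that add atoms: none
Why: Base-mediated E1cB dehydration of the β-hydroxy ketone (the closing half of a Robinson annulation), in which any retro-aldol/aldol equilibration converges on the same conjugated enone, the C4 and C5 centres are erased, and the quaternary C10 and the non-enolisable C7 are untouched.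

Step 7
Reactants: 12 (4aS,7R)-1,4a-dimethyl-7-(2-methyl-1,3-dioxolan-2-yl)-4,4a,5,6,7,8-hexahydronaphthalen-2(3H)-one
Product: 13 (2S,4aS,7R)-1,4a-dimethyl-7-(2-methyl-1,3-dioxolan-2-yl)-2,3,4,4a,5,6,7,8-octahydronaphthalen-2-ol
Conditions: NaBH4, CeCl3·7H2O, MeOH, −78 to 0 °C
Reagents that add atoms: none
Why: Luche 1,2-reduction, in which hydride is delivered axially to C3 from the α face as in steroidal and eudesmane 4-en-3-ones, so the equatorial 3β-alcohol (3S) should predominate.

Step 8
Reactants: 13 (2S,4aS,7R)-1,4a-dimethyl-7-(2-methyl-1,3-dioxolan-2-yl)-2,3,4,4a,5,6,7,8-octahydronaphthalen-2-ol; 14 angelic acid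
Product: 16 (2S,4aS,7R)-1,4a-dimethyl-7-(2-methyl-1,3-dioxolan-2-yl)-2,3,4,4a,5,6,7,8-octahydronaphthalen-2-yl (2Z)-2-methylbut-2-enoate, via mixed anhydride 15 (not isolated)
Conditions: 14, 2,4,6-trichlorobenzoyl chloride, Et3N, toluene, rt; then 13, toluene, 80 °C
Reagents that add atoms: none
Why: Yamaguchi-type esterification through the mixed anhydride, run without a nucleophilic amine catalyst, acylates the allylic alcohol with retention at C3 and should avoid Z-to-E isomerisation of the angelate to the tiglate.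

Step 9
Reactants: 16 (2S,4aS,7R)-1,4a-dimethyl-7-(2-methyl-1,3-dioxolan-2-yl)-2,3,4,4a,5,6,7,8-octahydronaphthalen-2-yl (2Z)-2-methylbut-2-enoate
Product: 17 (2S,4aS,7R)-7-acetyl-1,4a-dimethyl-2,3,4,4a,5,6,7,8-octahydronaphthalen-2-yl (2Z)-2-methylbut-2-enoate
Conditions: TsOH·H2O (cat.), THF/H2O, 40 °C
Reagents that add atoms: water, O
Why: Mild acid-catalysed ketal hydrolysis that should not ionise the allylic ester; C7 is not at risk because its acetyl group is already in the favoured equatorial position.

Step 10
Reactants: 17 (2S,4aS,7R)-7-acetyl-1,4a-dimethyl-2,3,4,4a,5,6,7,8-octahydronaphthalen-2-yl (2Z)-2-methylbut-2-enoate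
Product: 19 (2S,4aS,7R)-1,4a-dimethyl-7-[1-(trifluoromethanesulfonyloxy)ethenyl]-2,3,4,4a,5,6,7,8-octahydronaphthalen-2-yl (2Z)-2-methylbut-2-enoate, via potassium enolate 18 (not isolated)
Conditions: KN(SiMe3)2 (KHMDS, 1.05 equiv), THF, −78 °C; then PhNTf2, −78 to 0 °C; aq NH4Cl
Reagents that add atoms: N-phenylbis(trifluoromethanesulfonimide), O=S(=O)(N(c1ccccc1)S(=O)(=O)C(F)(F)F)C(F)(F)F
Why: Kinetic deprotonation of the methyl ketone by the hindered base occurs at the methyl group (less substituted enolate), and O-triflation fixes the terminal enol; the angelate has no α-hydrogen and should survive one equivalent of base at −78 °C.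

Step 11
Reactants: 19 (2S,4aS,7R)-1,4a-dimethyl-7-[1-(trifluoromethanesulfonyloxy)ethenyl]-2,3,4,4a,5,6,7,8-octahydronaphthalen-2-yl (2Z)-2-methylbut-2-enoate
Product: 20 methyl 2-[(2R,4aS,7S)-4a,8-dimethyl-7-{[(2Z)-2-methylbut-2-enoyl]oxy}-1,2,3,4,4a,5,6,7-octahydronaphthalen-2-yl]prop-2-enoate
Conditions: Pd(OAc)2 (5 mol %), PPh3, CO (1 atm), MeOH, Et3N, DMF, rt
Reagents that add atoms: carbon monoxide, [C-]#[O+]; methanol, CO
Why: Palladium-catalysed methoxycarbonylation of an enol triflate (oxidative addition to zerovalent palladium, CO insertion, methanolysis) gives the 2-substituted acrylate, and the hindered allylic angelate should not ionise at room temperature.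

Step 12
Reactants: 20 methyl 2-[(2R,4aS,7S)-4a,8-dimethyl-7-{[(2Z)-2-methylbut-2-enoyl]oxy}-1,2,3,4,4a,5,6,7-octahydronaphthalen-2-yl]prop-2-enoate
Product: 21 methyl 2-[(2R,4aS,7S,8aS)-8a-hydroperoxy-4a-methyl-8-methylidene-7-{[(2Z)-2-methylbut-2-enoyl]oxy}decahydronaphthalen-2-yl]prop-2-enoate (target)
Conditions: O2, tetraphenylporphyrin (cat.), visible light, CH2Cl2, 0 °C
Reagents that add atoms: dioxygen, O=O
Why: Schenck ene reaction, in which singlet oxygen attacks only the electron-rich tetrasubstituted C4=C5 olefin, approaches the α face anti to the axial C10 methyl, bonds to C5 and takes a hydrogen from the C15 methyl (geminal to the acyloxy-bearing C3), which should give the 5α-hydroperoxide (5S) and the C4=C15 olefin as in the photooxygenation of eudesm-4-enes.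

**Compound list**
1 | (R)-(−)-carvone | CC1=CC[C@H](CC1=O)C(C)=C | starting material
2 | (5R)-2-methyl-5-(3-methyl-1,2,4-trioxolan-3-yl)cyclohex-2-en-1-one (ozonide, not isolated) | CC1=CC[C@H](CC1=O)C2(C)OCOO2 | intermediate
3 | (5R)-5-acetyl-2-methylcyclohex-2-en-1-one | CC1=CC[C@H](CC1=O)C(C)=O | intermediate
4 | (5R)-2-methyl-5-(2-methyl-1,3-dioxolan-2-yl)cyclohex-2-en-1-one | CC1=CC[C@H](CC1=O)C2(C)OCCO2 | intermediate
5 | N-methoxy-N-methylpropanamide | CCC(=O)N(C)OC | starting material
6 | lithium (Z)-enolate of 5 (not isolated) | C/C=C(\O[Li])N(C)OC | intermediate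
7 | 2-[(1S,5R)-1-hydroxy-2-methyl-5-(2-methyl-1,3-dioxolan-2-yl)cyclohex-2-en-1-yl]-N-methoxy-N-methylpropanamide (C4 epimers) | CC1=CC[C@@H](C2(C)OCCO2)C[C@]1(O)C(C)C(=O)N(C)OC | intermediate
8 | 4-[(1S,5R)-1-hydroxy-2-methyl-5-(2-methyl-1,3-dioxolan-2-yl)cyclohex-2-en-1-yl]pent-1-en-3-one (C4 epimers) | CC1=CC[C@@H](C2(C)OCCO2)C[C@]1(O)C(C)C(=O)C=C | intermediate
9 | tertiary C10 radical formed from 8 by hydrogen-atom transfer to C9 (not isolated) | C[C]1CC[C@@H](C2(C)OCCO2)C[C@]1(O)C(C)C(=O)C=C | intermediate
10 | ring-closed C2 α-keto radical (not isolated) | C[C@@]12CC[C@@H](C3(C)OCCO3)C[C@]1(O)C(C)C(=O)[CH]C2 | intermediate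
11 | (4aS,7R,8aS)-8a-hydroxy-1,4a-dimethyl-7-(2-methyl-1,3-dioxolan-2-yl)octahydronaphthalen-2(1H)-one (cis-fused, C4 epimers) | C[C@@]12CC[C@@H](C3(C)OCCO3)C[C@]1(O)C(C)C(=O)CC2 | intermediate
12 | (4aS,7R)-1,4a-dimethyl-7-(2-methyl-1,3-dioxolan-2-yl)-4,4a,5,6,7,8-hexahydronaphthalen-2(3H)-one | C[C@@]12CC[C@@H](C3(C)OCCO3)CC1=C(C)C(=O)CC2 | intermediate
13 | (2S,4aS,7R)-1,4a-dimethyl-7-(2-methyl-1,3-dioxolan-2-yl)-2,3,4,4a,5,6,7,8-octahydronaphthalen-2-ol (3β-ol) | C[C@@]12CC[C@@H](C3(C)OCCO3)CC1=C(C)[C@@H](O)CC2 | intermediate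
14 | angelic acid, (2Z)-2-methylbut-2-enoic acid | C/C=C(/C)C(=O)O | starting material
15 | (2Z)-2-methylbut-2-enoic 2,4,6-trichlorobenzoic anhydride (not isolated) | C/C=C(/C)C(=O)OC(=O)c1c(Cl)cc(Cl)cc1Cl | intermediate
16 | (2S,4aS,7R)-1,4a-dimethyl-7-(2-methyl-1,3-dioxolan-2-yl)-2,3,4,4a,5,6,7,8-octahydronaphthalen-2-yl (2Z)-2-methylbut-2-enoate | C[C@@]12CC[C@@H](C3(C)OCCO3)CC1=C(C)[C@@H](OC(=O)/C(C)=C\C)CC2 | intermediate
17 | (2S,4aS,7R)-7-acetyl-1,4a-dimethyl-2,3,4,4a,5,6,7,8-octahydronaphthalen-2-yl (2Z)-2-methylbut-2-enoate | C[C@@]12CC[C@@H](C(C)=O)CC1=C(C)[C@@H](OC(=O)/C(C)=C\C)CC2 | intermediate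
18 | potassium enolate of 17 at the acetyl methyl group (not isolated) | C[C@@]12CC[C@@H](C(=C)O[K])CC1=C(C)[C@@H](OC(=O)/C(C)=C\C)CC2 | intermediate
19 | (2S,4aS,7R)-1,4a-dimethyl-7-[1-(trifluoromethanesulfonyloxy)ethenyl]-2,3,4,4a,5,6,7,8-octahydronaphthalen-2-yl (2Z)-2-methylbut-2-enoate | C[C@@]12CC[C@@H](C(=C)OS(=O)(=O)C(F)(F)F)CC1=C(C)[C@@H](OC(=O)/C(C)=C\C)CC2 | intermediate
20 | methyl 2-[(2R,4aS,7S)-4a,8-dimethyl-7-{[(2Z)-2-methylbut-2-enoyl]oxy}-1,2,3,4,4a,5,6,7-octahydronaphthalen-2-yl]prop-2-enoate (methyl 3β-angeloyloxyeudesma-4,11(13)-dien-12-oate) | C[C@@]12CC[C@@H](C(=C)C(=O)OC)CC1=C(C)[C@@H](OC(=O)/C(C)=C\C)CC2 | intermediate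
21 | methyl 2-[(2R,4aS,7S,8aS)-8a-hydroperoxy-4a-methyl-8-methylidene-7-{[(2Z)-2-methylbut-2-enoyl]oxy}decahydronaphthalen-2-yl]prop-2-enoate (methyl 3β-angeloyloxy-5α-hydroperoxyeudesma-4(15),11(13)-dien-12-oate) | C=C(C(=O)OC)[C@@H]1CC[C@@]2(C)CC[C@H](OC(=O)/C(C)=C\C)C(=C)[C@]2(OO)C1 | target

**Totals**
Total step count: 12. Longest linear sequence: 12 steps, from 1.

**Steps most likely to fail**

Step 5. The iron hydride may reduce the vinyl ketone, radical 9 may be reduced before it cyclises, or ring closure may occur from the wrong face and give the C10 epimer. The fallback sets out from 4 and comes back at 12, and makes the C1–C10 bond in an open-chain Michael step before ring A is closed by aldol condensation.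
- Conjugate reduction of 4 with LiBH(s-Bu)3 (THF, −78 °C) should give the saturated ketone (5R)-2-methyl-5-(2-methyl-1,3-dioxolan-2-yl)cyclohexan-1-one F1.
- Condensation with (R)-1-phenylethylamine (toluene, molecular sieves) should give the imine F2.
- Its secondary enamine tautomer should add to pent-1-en-3-one at the methyl-bearing carbon under control of the amine auxiliary (THF, 40 °C), and brief hydrolysis with dilute aqueous AcOH should release the 1,5-diketone (2S,5R)-2-methyl-5-(2-methyl-1,3-dioxolan-2-yl)-2-(3-oxopentyl)cyclohexan-1-one F3.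
- NaOMe in MeOH should then close ring A to 12.

Step 12. Hydrogen abstraction may occur at C6 instead of C15 (giving the 4-hydroperoxy-5-ene regioisomer), or oxygen may enter from the β face. The fallback sets out from 20 and comes back at 21, and replaces the pericyclic oxygenation by an ionic sequence.
- Epoxidation with mCPBA (NaHCO3, CH2Cl2, 0 °C) on the α face should give methyl 3β-angeloyloxy-4α,5α-epoxyeudesm-11(13)-en-12-oate F4.
- Syn-elimination with diethylaluminium 2,2,6,6-tetramethylpiperidide (toluene, 0 °C), which removes a hydrogen from the least hindered C15 methyl, should give the tertiary allylic alcohol methyl 3β-angeloyloxy-5α-hydroxyeudesma-4(15),11(13)-dien-12-oate F5.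
- Acid-catalysed perhydrolysis (anhydrous H2O2 in Et2O, cat. TsOH, 0 °C) should exchange the tertiary allylic hydroxyl for a hydroperoxy group, with capture at C5 trans to the C10 methyl, to give 21. This last exchange is the weakest link, because capture at C15 can compete.

Step 3. The basic amide enolate may enolise ketone 4 instead of adding, conjugate addition or retro-aldol cleavage may set in on warming, and facial selectivity may be low. The fallback sets out from 4 and comes back at 7.
- A Reformatsky reaction of 4 with ethyl 2-bromopropanoate and activated Zn (THF, 50 °C) uses a non-basic zinc enolate that adds 1,2 to enones, and should give ethyl 2-[(1S,5R)-1-hydroxy-2-methyl-5-(2-methyl-1,3-dioxolan-2-yl)cyclohex-2-en-1-yl]propanoate F6.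
- Direct aminolysis of the ester with MeNHOMe·HCl and i-PrMgCl (THF, −20 °C) should then give 7.

**Further compounds**
F1 | step 5 | (5R)-2-methyl-5-(2-methyl-1,3-dioxolan-2-yl)cyclohexan-1-one (C2 epimers) | CC1CC[C@@H](C2(C)OCCO2)CC1=O
F2 | step 5 | N-[(1R)-1-phenylethyl]imine of F1 | C[C@@H](N=C1C[C@H](C2(C)OCCO2)CCC1C)c1ccccc1
F3 | step 5 | (2S,5R)-2-methyl-5-(2-methyl-1,3-dioxolan-2-yl)-2-(3-oxopentyl)cyclohexan-1-one | CCC(=O)CC[C@]1(C)CC[C@@H](C2(C)OCCO2)CC1=O
F4 | step 12 | methyl 3β-angeloyloxy-4α,5α-epoxyeudesm-11(13)-en-12-oate | C[C@@]12CC[C@@H](C(=C)C(=O)OC)C[C@]13O[C@]3(C)[C@@H](OC(=O)/C(C)=C\C)CC2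
F5 | step 12 | methyl 3β-angeloyloxy-5α-hydroxyeudesma-4(15),11(13)-dien-12-oate | C=C(C(=O)OC)[C@@H]1CC[C@@]2(C)CC[C@H](OC(=O)/C(C)=C\C)C(=C)[C@]2(O)C1
F6 | step 3 | ethyl 2-[(1S,5R)-1-hydroxy-2-methyl-5-(2-methyl-1,3-dioxolan-2-yl)cyclohex-2-en-1-yl]propanoate (C4 epimers) | CC1=CC[C@@H](C2(C)OCCO2)C[C@]1(O)C(C)C(=O)OCC
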